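**Retrosynthetic overview**
1. The C6 enoate is put on last; the C6 oxygen comes from axial allylic hydroxylation of the exocyclic methylene, and the C1 2‑methylbutanoate from esterification of an α‑ketol.
2. The five‑membered enone ring is opened at C2–C3: titanium‑mediated alkyne–ester acyl substitution of an alkynyl α‑hydroxy ester, followed by E→Z equilibration of the ethylidene.
3. That ester comes from ketone methylenation, a glyoxylate aldol (C7a–C1) and a conjugate propynylation (C3a–C3) on (R)‑cryptone; both new bonds are trans by relay from C4.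
4. (R)‑Cryptone comes from catalytic desymmetrising dehydrogenation of 4‑isopropylcyclohexanone, which comes from hydrogenation of 4‑isopropylphenol.
5. Ring order: six‑membered ring first (from the arene), five‑membered ring second (step 6).

Assumption: 1‑propynylmagnesium bromide (THF solution), ethyl glyoxylate (toluene solution, cracked before use), (2R)‑2‑methylbutanoic acid and (2E)‑3‑methylpent‑2‑enoic acid are bought as catalogue items.

**Step 1**
Reactants: 1 4‑isopropylphenol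
Product: 2 4‑isopropylcyclohexanone
Conditions: H2 (10 bar), Pd/C (2 mol% Pd), AlCl3 (10 mol%), CH2Cl2, 50 °C
Reagents that add atoms: none
Why: Lewis‑acid‑assisted partial hydrogenation of a phenol on palladium (the cyclohexenol tautomerises to the ketone, whose AlCl3 complex resists further reduction); the product is achiral.

**Step 2**
Reactants: 2 4‑isopropylcyclohexanone
Product: 3 (4R)‑4‑(propan‑2‑yl)cyclohex‑2‑en‑1‑one [(R)‑cryptone]
Conditions: tBuCH(NH2)CH2NEt2·TfOH (single enantiomer, the one that gives the 4R enone; 20 mol%), IBX (1.3 equiv), DMSO/PhMe, 40 °C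
Reagents that add atoms: none
Why: Aminocatalytic desymmetrising dehydrogenation (oxidative enamine catalysis, IBX‑type ketone desaturation): the chiral primary amine engages one of the two enantiotopic α‑CH2–β‑CH2 arms as its enamine and IBX desaturates it, turning the prochiral C4 into the R stereocentre from which every later centre is relayed.

**Step 3**
Reactants: 3 (4R)‑4‑(propan‑2‑yl)cyclohex‑2‑en‑1‑one; 4 1‑propynylmagnesium bromide
Product: 6 tert‑butyl{[(3R,4R)‑4‑(propan‑2‑yl)‑3‑(prop‑1‑yn‑1‑yl)cyclohex‑1‑en‑1‑yl]oxy}dimethylsilane, via 1‑propynylzinc bromide 5 (not isolated)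
Conditions: 4, ZnBr2, THF/Et2O, 0 °C; then 3, TBSOTf, −40 to −20 °C; Et3N, aq. NaHCO3
Reagents that add atoms: tert‑butyldimethylsilyl trifluoromethanesulfonate, CC(C)(C)[Si](C)(C)OS(=O)(=O)C(F)(F)F; zinc bromide, [Zn+2].[Br-].[Br-] (zinc appears in 5 only)
Why: Silyl‑triflate‑promoted conjugate alkynylation with an alkynylzinc (Mukaiyama–Michael type): axial attack anti to the C4 isopropyl group sets C3 (future C3a) trans to it, and the enolate is trapped regiospecifically as the silyl enol ether.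

**Step 4**
Reactants: 6 tert‑butyl{[(3R,4R)‑4‑(propan‑2‑yl)‑3‑(prop‑1‑yn‑1‑yl)cyclohex‑1‑en‑1‑yl]oxy}dimethylsilane; 7 ethyl glyoxylate
Product: 8 ethyl (2R)‑2‑hydroxy‑2‑[(1R,2R,3R)‑6‑oxo‑3‑(propan‑2‑yl)‑2‑(prop‑1‑yn‑1‑yl)cyclohexyl]acetate
Conditions: TiCl4 (1.1 equiv), CH2Cl2, −78 °C; aq. NaHCO3
Reagents that add atoms: none
Why: Mukaiyama aldol with a bidentate aldehyde: the TiCl4‑chelated glyoxylate is attacked through an open transition state on the enol face anti to the adjacent propynyl group (2,3‑trans, future C7a), and the chelate enforces the syn aldol relationship that fixes the carbinol carbon (future C1) as R.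

**Step 5**
Reactants: 8 ethyl (2R)‑2‑hydroxy‑2‑[(1R,2R,3R)‑6‑oxo‑3‑(propan‑2‑yl)‑2‑(prop‑1‑yn‑1‑yl)cyclohexyl]acetate
Product: 9 ethyl (2R)‑2‑hydroxy‑2‑[(1S,2R,3R)‑6‑methylidene‑3‑(propan‑2‑yl)‑2‑(prop‑1‑yn‑1‑yl)cyclohexyl]acetate
Conditions: Zn, CH2Br2, TiCl4, THF (pre‑aged reagent); then 8, CH2Cl2, 0 °C to rt
Reagents that add atoms: dibromomethane, BrCBr
Why: Takai–Lombardo methylenation: the non‑basic zinc–titanium methylene reagent olefinates the ketone chemoselectively (ester, alkyne and free OH tolerated) without retro‑aldol or epimerisation at the α‑carbon; no new stereocentre (the descriptor at C1 of the ring changes only by priority).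

**Step 6**
Reactants: 9 ethyl (2R)‑2‑hydroxy‑2‑[(1S,2R,3R)‑6‑methylidene‑3‑(propan‑2‑yl)‑2‑(prop‑1‑yn‑1‑yl)cyclohexyl]acetate
Product: 12 (1R,3Z,3aR,4R,7aS)‑3‑ethylidene‑1‑hydroxy‑7‑methylidene‑4‑(propan‑2‑yl)octahydro‑2H‑inden‑2‑one, via vinyltitanium ketone 10 (not isolated), via E‑ethylidene ketol 11 (not isolated)
Conditions: iPrMgCl (1.0 equiv), Et2O, −78 °C; Ti(OiPr)4 (1.5 equiv), iPrMgCl (3.0 equiv), −78 to −40 °C; H2O; then crude, PBu3 (10 mol%), PhMe, 50 °C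
Reagents that add atoms: none
Why: Sato‑type titanium‑mediated intramolecular nucleophilic acyl substitution: the divalent titanium complex (η2‑propene)Ti(OiPr)2 exchanges onto the alkyne and the titanacyclopropene acylates at its ring‑side carbon with the ester (5‑exo, ethoxide lost), closing the cyclopentanone between two equatorial arms so the trans ring fusion is kept; syn protonolysis gives the E alkene, which reversible PBu3 conjugate addition equilibrates to the Z isomer that is free of allylic 1,3‑strain with the C3a–C4 bond.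

**Step 7**
Reactants: 12 (1R,3Z,3aR,4R,7aS)‑3‑ethylidene‑1‑hydroxy‑7‑methylidene‑4‑(propan‑2‑yl)octahydro‑2H‑inden‑2‑one; 13 (2R)‑2‑methylbutanoic acid
Product: 14 (1R,3Z,3aR,4R,7aS)‑3‑ethylidene‑7‑methylidene‑2‑oxo‑4‑(propan‑2‑yl)octahydro‑1H‑inden‑1‑yl (2R)‑2‑methylbutanoate
Conditions: DCC, DMAP (10 mol%), CH2Cl2, 0 °C
Reagents that add atoms: none
Why: Steglich esterification of the α‑ketol with retention at C1; low temperature and catalytic DMAP keep the α‑stereocentre of the acid and the base‑sensitive acyloin intact.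

**Step 8**
Reactants: 14 (1R,3Z,3aR,4R,7aS)‑3‑ethylidene‑7‑methylidene‑2‑oxo‑4‑(propan‑2‑yl)octahydro‑1H‑inden‑1‑yl (2R)‑2‑methylbutanoate
Product: 15 (1R,3Z,3aR,4R,6S,7aS)‑3‑ethylidene‑6‑hydroxy‑7‑methylidene‑2‑oxo‑4‑(propan‑2‑yl)octahydro‑1H‑inden‑1‑yl (2R)‑2‑methylbutanoate
Conditions: SeO2 (30 mol%), tBuOOH (3 equiv), CH2Cl2, 0 °C to rt
Reagents that add atoms: selenium dioxide, O=[Se]=O (catalytic oxygen carrier); tert‑butyl hydroperoxide, CC(C)(C)OO (terminal oxygen source)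
Why: Selenium dioxide allylic hydroxylation (ene reaction, then [2,3]‑sigmatropic shift): the electron‑rich 1,1‑disubstituted alkene reacts in preference to the enone, the ring CH2 (C6) is attacked rather than the hindered ring‑fusion CH, and oxygen is delivered axially to give 6S.

**Step 9**
Reactants: 15 (1R,3Z,3aR,4R,6S,7aS)‑3‑ethylidene‑6‑hydroxy‑7‑methylidene‑2‑oxo‑4‑(propan‑2‑yl)octahydro‑1H‑inden‑1‑yl (2R)‑2‑methylbutanoate; 16 (2E)‑3‑methylpent‑2‑enoic acid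
Product: 17 (1R,3Z,3aR,4R,6S,7aS)‑3‑ethylidene‑7‑methylidene‑1‑{[(2R)‑2‑methylbutanoyl]oxy}‑2‑oxo‑4‑(propan‑2‑yl)octahydro‑1H‑inden‑6‑yl (2E)‑3‑methylpent‑2‑enoate
Conditions: DCC, DMAP (10 mol%), CH2Cl2, 0 °C to rt
Reagents that add atoms: none
Why: Steglich esterification of the axial allylic alcohol with retention at C6; mild carbodiimide activation avoids isomerising the trisubstituted enoate.

**Compound list**
1 | 4‑isopropylphenol | CC(C)c1ccc(O)cc1 | starting material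
2 | 4‑isopropylcyclohexanone | CC(C)C1CCC(=O)CC1 | intermediate
3 | (4R)‑4‑(propan‑2‑yl)cyclohex‑2‑en‑1‑one | O=C1C=C[C@@H](C(C)C)CC1 | intermediate
4 | 1‑propynylmagnesium bromide | CC#C[Mg]Br | starting material
5 | 1‑propynylzinc bromide | CC#C[Zn]Br | intermediate
6 | tert‑butyl{[(3R,4R)‑4‑(propan‑2‑yl)‑3‑(prop‑1‑yn‑1‑yl)cyclohex‑1‑en‑1‑yl]oxy}dimethylsilane | CC(C)(C)[Si](C)(C)OC1=C[C@H](C#CC)[C@@H](C(C)C)CC1 | intermediate
7 | ethyl glyoxylate | CCOC(=O)C=O | starting material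
8 | ethyl (2R)‑2‑hydroxy‑2‑[(1R,2R,3R)‑6‑oxo‑3‑(propan‑2‑yl)‑2‑(prop‑1‑yn‑1‑yl)cyclohexyl]acetate | O=C1[C@@H]([C@@H](O)C(=O)OCC)[C@H](C#CC)[C@@H](C(C)C)CC1 | intermediate
9 | ethyl (2R)‑2‑hydroxy‑2‑[(1S,2R,3R)‑6‑methylidene‑3‑(propan‑2‑yl)‑2‑(prop‑1‑yn‑1‑yl)cyclohexyl]acetate | C=C1[C@@H]([C@@H](O)C(=O)OCC)[C@H](C#CC)[C@@H](C(C)C)CC1 | intermediate
10 | vinyltitanium ketone: (1R,3aR,4R,7aS)‑1‑(chloromagnesiooxy)‑3‑{1‑[ethoxybis(propan‑2‑yloxy)titanio]ethylidene}‑7‑methylidene‑4‑(propan‑2‑yl)octahydro‑2H‑inden‑2‑one, titanium cis to the ring carbonyl | C=C1[C@@H]2[C@H](/C(=C(\C)[Ti](OCC)(OC(C)C)OC(C)C)C(=O)[C@@H]2O[Mg]Cl)[C@@H](C(C)C)CC1 | intermediate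
11 | (1R,3E,3aR,4R,7aS)‑3‑ethylidene‑1‑hydroxy‑7‑methylidene‑4‑(propan‑2‑yl)octahydro‑2H‑inden‑2‑one | C=C1[C@@H]2[C@H](/C(=C\C)C(=O)[C@@H]2O)[C@@H](C(C)C)CC1 | intermediate
12 | (1R,3Z,3aR,4R,7aS)‑3‑ethylidene‑1‑hydroxy‑7‑methylidene‑4‑(propan‑2‑yl)octahydro‑2H‑inden‑2‑one | C=C1[C@@H]2[C@H](/C(=C/C)C(=O)[C@@H]2O)[C@@H](C(C)C)CC1 | intermediate
13 | (2R)‑2‑methylbutanoic acid | CC[C@@H](C)C(=O)O | starting material
14 | (1R,3Z,3aR,4R,7aS)‑3‑ethylidene‑7‑methylidene‑2‑oxo‑4‑(propan‑2‑yl)octahydro‑1H‑inden‑1‑yl (2R)‑2‑methylbutanoate | C=C1[C@@H]2[C@H](/C(=C/C)C(=O)[C@@H]2OC(=O)[C@H](C)CC)[C@@H](C(C)C)CC1 | intermediate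
15 | (1R,3Z,3aR,4R,6S,7aS)‑3‑ethylidene‑6‑hydroxy‑7‑methylidene‑2‑oxo‑4‑(propan‑2‑yl)octahydro‑1H‑inden‑1‑yl (2R)‑2‑methylbutanoate | C=C1[C@@H]2[C@H](/C(=C/C)C(=O)[C@@H]2OC(=O)[C@H](C)CC)[C@@H](C(C)C)C[C@@H]1O | intermediate
16 | (2E)‑3‑methylpent‑2‑enoic acid | CC/C(C)=C/C(=O)O | starting material
17 | (1R,3Z,3aR,4R,6S,7aS)‑3‑ethylidene‑7‑methylidene‑1‑{[(2R)‑2‑methylbutanoyl]oxy}‑2‑oxo‑4‑(propan‑2‑yl)octahydro‑1H‑inden‑6‑yl (2E)‑3‑methylpent‑2‑enoate | C=C1[C@@H]2[C@H](/C(=C/C)C(=O)[C@@H]2OC(=O)[C@H](C)CC)[C@@H](C(C)C)C[C@@H]1OC(=O)/C=C(\C)CC | target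

**Totals and risks**
Total step count: 9. Longest linear sequence: 9 (1 to 17); the small partners 4, 7, 13 and 16 are bought.

Most likely to fail:

Step 2 (desymmetrising dehydrogenation). The risks are a moderate enantiomeric excess, over‑oxidation of the enone back to 4‑isopropylphenol, and oxidation of the amine catalyst by IBX. Fallback, from 2 back to 3: enantiotopic deprotonation of 2 with the lithium amide of enantiopure bis(1‑phenylethyl)amine (the antipode that gives the 4S enol silane) and TMSCl as internal quench in THF at −100 °C gives trimethyl{[(4S)‑4‑(propan‑2‑yl)cyclohex‑1‑en‑1‑yl]oxy}silane F1. Saegusa–Ito oxidation of F1 with Pd(OAc)2 in MeCN then returns to 3.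

Step 6 (titanium‑mediated ring closure and E→Z equilibration). The free α‑hydroxy ester may tie up the titanium reagent, Kulinkovich‑type attack on the ester may compete, and the Z preference of the ethylidene rests on a strain argument. Fallback, from 6 back to 14, using a rhodium alkyne hydroacylation instead: 6 is cleaved with MeLi, transmetalated with ClTi(OiPr)3 and added to acrolein to give the syn aldol (2R,3R,4R)‑2‑[(1S)‑1‑hydroxyprop‑2‑en‑1‑yl]‑4‑(propan‑2‑yl)‑3‑(prop‑1‑yn‑1‑yl)cyclohexan‑1‑one F2. Steglich esterification with 13 gives (1S)‑1‑[(1R,2R,3R)‑6‑oxo‑3‑(propan‑2‑yl)‑2‑(prop‑1‑yn‑1‑yl)cyclohexyl]prop‑2‑en‑1‑yl (2R)‑2‑methylbutanoate F3. Cleavage of the vinyl group with OsO4 (cat.), NaIO4 and 2,6‑lutidine, which leaves the alkyne alone, gives (1R)‑2‑oxo‑1‑[(1R,2R,3R)‑6‑oxo‑3‑(propan‑2‑yl)‑2‑(prop‑1‑yn‑1‑yl)cyclohexyl]ethyl (2R)‑2‑methylbutanoate F4. [Rh(dppe)]ClO4 (5 mol%) in acetone at rt closes the ring by intramolecular alkyne hydroacylation to (1R,3E,3aR,4R,7aR)‑3‑ethylidene‑2,7‑dioxo‑4‑(propan‑2‑yl)octahydro‑1H‑inden‑1‑yl (2R)‑2‑methylbutanoate F5. PhSSPh (cat.) under light equilibrates F5 to (1R,3Z,3aR,4R,7aR)‑3‑ethylidene‑2,7‑dioxo‑4‑(propan‑2‑yl)octahydro‑1H‑inden‑1‑yl (2R)‑2‑methylbutanoate F6. Takai–Lombardo methylenation of F6 (Zn, CH2Br2, TiCl4), where the saturated six‑ring ketone should react before the cross‑conjugated enone, gives 14.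

Step 8 (allylic hydroxylation). The risks are competing oxidation at the ring‑fusion CH or the ethylidene methyl, over‑oxidation to the enone, and a wrong C6 epimer. Fallback, from 14 directly to 17, using a copper‑catalysed radical allylic acyloxylation that installs the ester in one operation: acid 16 is converted with tBuOOH and DCC into tert‑butyl (2E)‑3‑methylpent‑2‑eneperoxoate F7. A Kharasch–Sosnovsky reaction of 14 with F7 and CuBr (5 mol%) in PhH at 70 °C (tert‑butoxyl abstracts the C6 hydrogen, and the allylcopper carboxylate collapses to the ester with the exocyclic alkene retained) then gives 17.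

**Further compounds**
F1 | step 2 | trimethyl{[(4S)‑4‑(propan‑2‑yl)cyclohex‑1‑en‑1‑yl]oxy}silane | C[Si](C)(C)OC1=CC[C@@H](C(C)C)CC1
F2 | step 6 | (2R,3R,4R)‑2‑[(1S)‑1‑hydroxyprop‑2‑en‑1‑yl]‑4‑(propan‑2‑yl)‑3‑(prop‑1‑yn‑1‑yl)cyclohexan‑1‑one | O=C1[C@@H]([C@@H](O)C=C)[C@H](C#CC)[C@@H](C(C)C)CC1
F3 | step 6 | (1S)‑1‑[(1R,2R,3R)‑6‑oxo‑3‑(propan‑2‑yl)‑2‑(prop‑1‑yn‑1‑yl)cyclohexyl]prop‑2‑en‑1‑yl (2R)‑2‑methylbutanoate | O=C1[C@@H]([C@@H](OC(=O)[C@H](C)CC)C=C)[C@H](C#CC)[C@@H](C(C)C)CC1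
F4 | step 6 | (1R)‑2‑oxo‑1‑[(1R,2R,3R)‑6‑oxo‑3‑(propan‑2‑yl)‑2‑(prop‑1‑yn‑1‑yl)cyclohexyl]ethyl (2R)‑2‑methylbutanoate | O=C1[C@@H]([C@@H](OC(=O)[C@H](C)CC)C=O)[C@H](C#CC)[C@@H](C(C)C)CC1
F5 | step 6 | (1R,3E,3aR,4R,7aR)‑3‑ethylidene‑2,7‑dioxo‑4‑(propan‑2‑yl)octahydro‑1H‑inden‑1‑yl (2R)‑2‑methylbutanoate | O=C1[C@@H]2[C@H](/C(=C\C)C(=O)[C@@H]2OC(=O)[C@H](C)CC)[C@@H](C(C)C)CC1
F6 | step 6 | (1R,3Z,3aR,4R,7aR)‑3‑ethylidene‑2,7‑dioxo‑4‑(propan‑2‑yl)octahydro‑1H‑inden‑1‑yl (2R)‑2‑methylbutanoate | O=C1[C@@H]2[C@H](/C(=C/C)C(=O)[C@@H]2OC(=O)[C@H](C)CC)[C@@H](C(C)C)CC1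
F7 | step 8 | tert‑butyl (2E)‑3‑methylpent‑2‑eneperoxoate | CC/C(C)=C/C(=O)OOC(C)(C)C
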